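Each quaternary benzylic carbon carries methyl, vinyl and homogeranyl, so it is C3 of a farnesyl unit whose C2=C3 olefin has been transposed to the vinyl group. The route cuts the bond between that carbon and C5 of the 1,2,3-trioxygenated ring. In the key step the complete diaryl ether, carrying the R side chain on the other ring and metalated at C5 as an aryl(diethyl)aluminium, attacks (2E,6E)-farnesyl diethyl phosphate in an NHC–copper-catalysed enantioselective SN2′ substitution. One operation joins the C15 chain, creates the vinyl group and sets the S quaternary centre under catalyst control; the precursor is a tris-MOM-protected aryl bromide.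

Key step: step 7

Remark: L denotes the enantiomer of the chiral sulfonate-bridged bidentate NHC ligand (4,5-diphenylimidazolin-2-ylidene type, used as its Ag(I) complex with CuCl2·2H2O) that directs an aryl group to the Re face of C3 of 2 (R product); ent-L directs it to the Si face (S product). Which backbone configuration corresponds to L is to be fixed on compound 6.

Step 1
Reactants: 1 (2E,6E)-farnesol
Product: 2 (2E,6E)-farnesyl diethyl phosphate
Conditions: (EtO)2P(O)Cl, Et3N, DMAP (cat.), CH2Cl2, 0 °C → rt
Reagents that add atoms: diethyl chlorophosphate, CCOP(=O)(Cl)OCC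
Why: Phosphorylation of a primary allylic alcohol (nucleophilic substitution at phosphorus) leaves both E olefins untouched and installs the leaving group needed for copper-catalysed SN2′ chemistry.

Step 2
Reactants: 3 1-bromo-4-(methoxymethoxy)benzene; 2 (2E,6E)-farnesyl diethyl phosphate
Product: 6 1-(methoxymethoxy)-4-[(3R,6E)-3,7,11-trimethyldodeca-1,6,10-trien-3-yl]benzene, via aryllithium 4 (not isolated), via arylaluminium 5 (not isolated)
Conditions: 3 (excess), t-BuLi (2 equiv per Br), Et2O, −78 °C; Et2AlCl, −78 °C → rt; then 2, NHC–Ag complex of L (cat.), CuCl2·2H2O (cat.), THF, −30 °C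
Reagents that add atoms: none
Why: Bromine–lithium exchange and Li→Al transmetalation give 5, which enters the NHC–Cu-catalysed enantioselective SN2′ allylic substitution of the E-trisubstituted allylic phosphate (aryl should transfer in preference to ethyl); ligand L directs the aryl group to the Re face of C3 and so sets the R quaternary centre.

Step 3
Reactants: 6 1-(methoxymethoxy)-4-[(3R,6E)-3,7,11-trimethyldodeca-1,6,10-trien-3-yl]benzene
Product: 8 2-iodo-1-(methoxymethoxy)-4-[(3R,6E)-3,7,11-trimethyldodeca-1,6,10-trien-3-yl]benzene, via ortho-lithiated arene 7 (not isolated)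
Conditions: s-BuLi, TMEDA, THF, −78 °C; then I2, −78 °C → rt
Reagents that add atoms: iodine, II
Why: Directed ortho-metalation by the MOM ether (both ortho positions are equivalent) followed by iodinolysis of the aryllithium; the quaternary centre has no acidic hydrogen and is unaffected.

Step 4
Reactants: 9 5-bromo-2,3-dihydroxybenzaldehyde
Product: 10 5-bromo-2,3-bis(methoxymethoxy)benzaldehyde
Conditions: MOMCl, i-Pr2NEt, CH2Cl2, 0 °C → rt
Reagents that add atoms: chloromethyl methyl ether (MOMCl), COCCl
Why: Base-mediated O-alkylation (MOM protection) of both phenols, which also keeps the ring electron-rich enough for aryl migration in the next step.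

Step 5
Reactants: 10 5-bromo-2,3-bis(methoxymethoxy)benzaldehyde
Product: 12 5-bromo-2,3-bis(methoxymethoxy)phenol, via aryl formate 11 (not isolated)
Conditions: mCPBA, CH2Cl2, 0 °C → rt; aq. NaHCO3 wash; then K2CO3 (cat.), MeOH, rt
Reagents that add atoms: mCPBA (3-chloroperoxybenzoic acid), OOC(=O)c1cccc(Cl)c1
Why: Baeyer–Villiger (Dakin-type) oxidation of the electron-rich ortho-alkoxy benzaldehyde should proceed with aryl migration to the formate, and mild methanolysis frees the phenol at the former formyl carbon.

Step 6
Reactants: 8 2-iodo-1-(methoxymethoxy)-4-[(3R,6E)-3,7,11-trimethyldodeca-1,6,10-trien-3-yl]benzene; 12 5-bromo-2,3-bis(methoxymethoxy)phenol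
Product: 13 5-bromo-1,2-bis(methoxymethoxy)-3-{2-(methoxymethoxy)-5-[(3R,6E)-3,7,11-trimethyldodeca-1,6,10-trien-3-yl]phenoxy}benzene
Conditions: CuI (cat.), picolinic acid (cat.), K3PO4, DMSO, 80 °C
Reagents that add atoms: none
Why: Ullmann-type copper-catalysed diaryl ether synthesis with picolinic acid as ligand copes with ortho-oxygenated partners, and the C–I bond of 8 should react in preference to the C–Br bond, which is kept for step 7.

Step 7
Reactants: 13 5-bromo-1,2-bis(methoxymethoxy)-3-{2-(methoxymethoxy)-5-[(3R,6E)-3,7,11-trimethyldodeca-1,6,10-trien-3-yl]phenoxy}benzene; 2 (2E,6E)-farnesyl diethyl phosphate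
Product: 16 1,2-bis(methoxymethoxy)-3-{2-(methoxymethoxy)-5-[(3R,6E)-3,7,11-trimethyldodeca-1,6,10-trien-3-yl]phenoxy}-5-[(3S,6E)-3,7,11-trimethyldodeca-1,6,10-trien-3-yl]benzene, via aryllithium 14 (not isolated), via arylaluminium 15 (not isolated)
Conditions: 13, t-BuLi (2 equiv), Et2O/THF, −78 °C; Et2AlCl, −78 °C → rt; then 2 (1.5 equiv), NHC–Ag complex of ent-L (cat.), CuCl2·2H2O (cat.), THF, −30 → −15 °C
Reagents that add atoms: none
Why: Bromine–lithium exchange and Li→Al transmetalation give aryl(diethyl)aluminium 15, whose aryl group passes to the sulfonate-bridged NHC–Cu(I) centre; the aryl–copper species adds to the C2=C3 olefin of 2 anti to the phosphate (SN2′ oxidative addition) and reductive elimination from the Cu(III) allyl forms the aryl–C3 bond while the C1=C2 vinyl group appears. The closest known reaction type is the NHC–Cu-catalysed enantioselective allylic substitution of E-trisubstituted allylic phosphates with aryl(dialkyl)aluminium reagents, which builds aryl/methyl/vinyl quaternary carbons from geranyl-type phosphates. No ring is closed. The new S centre is set by ligand ent-L, which steers the aryl group to the Si face of C3 of the 2E olefin; the R centre on the other ring is too remote to interfere, so the step is catalyst-controlled and the ligand antipodal to that of step 2 gives the R,S pattern. The step needs γ- over α-selectivity (secured by the copper–phosphate SN2′ pathway), aryl over ethyl transfer (aryl is expected to be the faster-transferring group on aluminium) and site selectivity for the allylic phosphate over the unactivated olefins (only the phosphate-bearing olefin is electrophilic); a geometrically pure 2E phosphate is required because the 2Z isomer would lead to the opposite configuration.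

Step 8
Reactants: 16 1,2-bis(methoxymethoxy)-3-{2-(methoxymethoxy)-5-[(3R,6E)-3,7,11-trimethyldodeca-1,6,10-trien-3-yl]phenoxy}-5-[(3S,6E)-3,7,11-trimethyldodeca-1,6,10-trien-3-yl]benzene
Product: 17 3-{2-hydroxy-5-[(3R,6E)-3,7,11-trimethyldodeca-1,6,10-trien-3-yl]phenoxy}-5-[(3S,6E)-3,7,11-trimethyldodeca-1,6,10-trien-3-yl]benzene-1,2-diol (target)
Conditions: dilute HCl, MeOH/THF, 40 °C, degassed, under argon
Reagents that add atoms: none
Why: Acid-catalysed acetal solvolysis (MOM cleavage by transacetalisation with methanol) frees the three phenols; no hydroxyl lies ortho to a side chain, so chroman formation is not possible, and the quaternary centres cannot epimerise.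

Compound list
1 | (2E,6E)-farnesol | OC/C=C(\C)CC/C=C(\C)CCC=C(C)C | starting material
2 | (2E,6E)-farnesyl diethyl phosphate | CCOP(=O)(OCC)OC/C=C(\C)CC/C=C(\C)CCC=C(C)C | intermediate
3 | 1-bromo-4-(methoxymethoxy)benzene | COCOc1ccc(Br)cc1 | starting material
4 | [4-(methoxymethoxy)phenyl]lithium | COCOc1ccc([Li])cc1 | intermediate
5 | diethyl[4-(methoxymethoxy)phenyl]aluminium | CC[Al](CC)c1ccc(OCOC)cc1 | intermediate
6 | 1-(methoxymethoxy)-4-[(3R,6E)-3,7,11-trimethyldodeca-1,6,10-trien-3-yl]benzene | C=C[C@@](C)(CC/C=C(\C)CCC=C(C)C)c1ccc(OCOC)cc1 | intermediate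
7 | {2-(methoxymethoxy)-5-[(3R,6E)-3,7,11-trimethyldodeca-1,6,10-trien-3-yl]phenyl}lithium | C=C[C@@](C)(CC/C=C(\C)CCC=C(C)C)c1ccc(OCOC)c([Li])c1 | intermediate
8 | 2-iodo-1-(methoxymethoxy)-4-[(3R,6E)-3,7,11-trimethyldodeca-1,6,10-trien-3-yl]benzene | C=C[C@@](C)(CC/C=C(\C)CCC=C(C)C)c1ccc(OCOC)c(I)c1 | intermediate
9 | 5-bromo-2,3-dihydroxybenzaldehyde | O=Cc1cc(Br)cc(O)c1O | starting material
10 | 5-bromo-2,3-bis(methoxymethoxy)benzaldehyde | O=Cc1cc(Br)cc(OCOC)c1OCOC | intermediate
11 | 5-bromo-2,3-bis(methoxymethoxy)phenyl formate | O=COc1cc(Br)cc(OCOC)c1OCOC | intermediate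
12 | 5-bromo-2,3-bis(methoxymethoxy)phenol | Oc1cc(Br)cc(OCOC)c1OCOC | intermediate
13 | 5-bromo-1,2-bis(methoxymethoxy)-3-{2-(methoxymethoxy)-5-[(3R,6E)-3,7,11-trimethyldodeca-1,6,10-trien-3-yl]phenoxy}benzene | C=C[C@@](C)(CC/C=C(\C)CCC=C(C)C)c1ccc(OCOC)c(Oc2cc(Br)cc(OCOC)c2OCOC)c1 | intermediate
14 | aryllithium from 13 (Li in place of Br) | C=C[C@@](C)(CC/C=C(\C)CCC=C(C)C)c1ccc(OCOC)c(Oc2cc([Li])cc(OCOC)c2OCOC)c1 | intermediate
15 | aryl(diethyl)aluminium from 14 (AlEt2 in place of Li) | C=C[C@@](C)(CC/C=C(\C)CCC=C(C)C)c1ccc(OCOC)c(Oc2cc([Al](CC)CC)cc(OCOC)c2OCOC)c1 | intermediate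
16 | 1,2-bis(methoxymethoxy)-3-{2-(methoxymethoxy)-5-[(3R,6E)-3,7,11-trimethyldodeca-1,6,10-trien-3-yl]phenoxy}-5-[(3S,6E)-3,7,11-trimethyldodeca-1,6,10-trien-3-yl]benzene | C=C[C@@](C)(CC/C=C(\C)CCC=C(C)C)c1ccc(OCOC)c(Oc2cc([C@](C)(C=C)CC/C=C(\C)CCC=C(C)C)cc(OCOC)c2OCOC)c1 | intermediate
17 | 3-{2-hydroxy-5-[(3R,6E)-3,7,11-trimethyldodeca-1,6,10-trien-3-yl]phenoxy}-5-[(3S,6E)-3,7,11-trimethyldodeca-1,6,10-trien-3-yl]benzene-1,2-diol | C=C[C@@](C)(CC/C=C(\C)CCC=C(C)C)c1ccc(O)c(Oc2cc([C@](C)(C=C)CC/C=C(\C)CCC=C(C)C)cc(O)c2O)c1 | target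

Total step count: 8
Longest linear sequence: 6 steps (steps 1, 2, 3, 6, 7, 8); steps 4 and 5 form the convergent branch.

Steps most likely to fail

1. Step 7. The aryl metal of the large, polyoxygenated fragment may be quenched by proton transfer before it reaches copper, ethyl may transfer in competition with the hindered aryl group, and catalyst control of the face may erode; any loss of facial control here or in step 2 gives diastereomers that differ only at two remote centres and would be hard to separate. Fallback: setting out from 13, a Miyaura borylation (bis(neopentyl glycolato)diboron, PdCl2(dppf), KOAc, dioxane, 80 °C) should give the aryl neopentylglycol boronate F1. F1 is then used in the copper-catalysed γ-selective asymmetric allylic arylation of 2 with an arylboronate (CuCl, chiral hydroxy-armed NHC of the Si-face-directing enantiomer, NaOMe, THF, 30 °C), which comes back to the route at 16. This avoids organolithium and organoaluminium species altogether.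

2. Step 6. Oxidative addition into the unhindered C–Br bond may compete with the ortho-oxygenated C–I bond, leading to self-condensation of the bromophenol and over-arylation, and the coupling of two ortho-oxygenated partners may be slow enough for hydrodeiodination to intervene. Fallback: setting out from 6, the ortho-lithiation of step 3 is quenched with B(OiPr)3 and aqueous acid to give the arylboronic acid F2. A Chan–Lam oxidative coupling of F2 with 12 (Cu(OAc)2, pyridine, 4 Å MS, air, CH2Cl2, rt) comes back to the route at 13; copper(II) aryl transfer from boron does not engage the C–Br bond.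

3. Step 8. Protonation of the trisubstituted olefins may start cyclisation or solvent addition along the 1,5-diene chains before all three acetals are cleaved, and the freed catechol may oxidise in air. Fallback: setting out from 16, silyl-transfer cleavage of the aromatic MOM ethers (TESOTf, 2,2′-bipyridyl, CH2Cl2, 0 °C) should give the tris(triethylsilyl) ether F3 under non-protic conditions. Buffered fluoride (TBAF, AcOH, THF, 0 °C, degassed) then frees the phenols and comes back to the route at 17.

Further compounds
F1 | step 7 | 2-{3,4-bis(methoxymethoxy)-5-{2-(methoxymethoxy)-5-[(3R,6E)-3,7,11-trimethyldodeca-1,6,10-trien-3-yl]phenoxy}phenyl}-5,5-dimethyl-1,3,2-dioxaborinane | C=C[C@@](C)(CC/C=C(\C)CCC=C(C)C)c1ccc(OCOC)c(Oc2cc(B3OCC(C)(C)CO3)cc(OCOC)c2OCOC)c1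
F2 | step 6 | {2-(methoxymethoxy)-5-[(3R,6E)-3,7,11-trimethyldodeca-1,6,10-trien-3-yl]phenyl}boronic acid | C=C[C@@](C)(CC/C=C(\C)CCC=C(C)C)c1ccc(OCOC)c(B(O)O)c1
F3 | step 8 | 1,2-bis(triethylsilyloxy)-3-{2-(triethylsilyloxy)-5-[(3R,6E)-3,7,11-trimethyldodeca-1,6,10-trien-3-yl]phenoxy}-5-[(3S,6E)-3,7,11-trimethyldodeca-1,6,10-trien-3-yl]benzene | C=C[C@@](C)(CC/C=C(\C)CCC=C(C)C)c1ccc(O[Si](CC)(CC)CC)c(Oc2cc([C@](C)(C=C)CC/C=C(\C)CCC=C(C)C)cc(O[Si](CC)(CC)CC)c2O[Si](CC)(CC)CC)c1
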